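The teal run slows while most of its Z stands unturned: between 13 min and 21 min E gains 0.900 mM, with 13.0 mM made from 50.0 mM of Z. The grey run, with half the Z and the same G, reads 13.4 mM at that time. The red run over the teal run gives 1.49 in E at 21 min for 1.48 in G. So in these runs the E read at 21 min goes with G and not with Z.

| flask | Z | G | time |
|---|---|---|---|
| teal | 50.0 mM | 2.50 mM |  |
| red | 50.0 mM | 3.70 mM |  |
| grey | 25.0 mM | 2.50 mM |  |
| ochre | 50.0 mM | 2.50 mM | 52 min |

- teal run (time / min: [E] / mM): 0.84: 1.1; 1.3: 3.0; 2.1: 4.1; 3.3: 5.8; 5.3: 8.4; 8.4: 10.3; 13: 12.1; 21: 13.0
- red run (time / min: [E] / mM): 0.84: 2.7; 1.3: 3.9; 2.1: 5.7; 3.3: 8.5; 5.3: 12.2; 8.4: 15.9; 13: 18.3; 21: 19.4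
- grey run (time / min: [E] / mM): 0.84: 2.3; 1.3: 2.8; 2.1: 4.7; 3.3: 6.6; 5.3: 9.0; 8.4: 10.8; 13: 12.7; 21: 13.4

(standard deviation of a reading: 0.3 mM)

- apparent order in [G] of the starting rate, round the charge of the teal run (the rate where two percent of its Z have turned into E)
- apparent order in [Z] of the starting rate, round the charge of the teal run (the rate where two percent of its Z have turned into E) (one fixed amount of E, the same in the runs compared)
- E in the ochre run at 52 min, as a share of the Z charged

- Overall: Z -> E, with G as catalyst.
- Constant volume, constant temperature.
- The analysis sees a species whether free or bound.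
- An order is taken over about fifteen percent of the charge, up and down.

The number to reckon is the turnover capacity (the field's turnover number), the E finally made per G charged, and two runs give it from separate readings by one reckoning. In the teal run, E gains 3.70 mM from 5.3 min to 13 min and then 0.900 mM over the next interval of nearly equal length, so each interval yields 0.243 of the one before. If later intervals keep that ratio, the gains still to come add up to 0.289 mM. That gives 5.32 E per G. The same reckoning on the red run, from other readings and another charge of G, gives 5.31. The scatter of one reading is worth 0.120 per G in the teal run, and the two values differ by less, though both rest on the same assumed ratio for the tail.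

The ochre run repeats the teal charge, and on that ratio hardly any of the tail remains by 52 min. The teal value then gives 26.6% of the Z charged, and the red value gives 26.5%.

The forecast sets 27.3% (range 26% to 29.5%), higher than this reckoning but with the reckoning inside its range. For the orders it gives 1 in [G] (range 0.8 to 1.2) and −0.2 in [Z] (range −0.5 to 0.1). Its ground for the stop is that “the catalyst is dying, not reaching equilibrium”.

The ochre run gives 26.7% at 52 min, the order in [G] is 1.1, and the order in [Z] is −0.46, lower than the forecast's −0.2.

    G + Z ⇌ GZ, settled at all times (146.0 L mol⁻¹)
    GZ → E + G (2.064 min⁻¹)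
    GZ → Vy + Z (0.3858 min⁻¹)
    GZ + Z ⇌ GZ2, settled at all times (24.80 L mol⁻¹)

The parking of GZ + Z as GZ2 makes no difference to that E at 52 min. On the grey run, 5.32 E per G and 2.50 mM of G give 13.3 mM, which is 53.2% of its 25.0 mM of Z, and the E of the grey run comes to half of that Z at 13.0 min.

Readings and results are simulated for substances that don't exist.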